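Read at 1.0 min and again at 1.5 h, this flask need not show the same share of other capture product in the two capture products together.

| flask | solid substrate | first nucleophile | second nucleophile | remark | time |
|---|---|---|---|---|---|
| spring | 1.5 M | 1.95 M | 0.75 M | run made earlier |  |
| dawn | 1.5 M | 1.95 M | 1.1 M | run made earlier |  |
| flask | 1.5 M | 1.95 M | 1.50 M |  | 1.5 h |

| run | time / min | other capture product / % | target / % | solid substrate / % |
|---|---|---|---|---|
| spring | 10.0 | 3.3 | 4.5 | 49.2 |
| spring | 20.0 | 7.2 | 6.3 | 0 |
| spring | 30.0 | 7.0 | 6.1 | 0 |
| spring | 40.0 | 6.8 | 6.4 | 0 |
| spring | 50.0 | 6.3 | 5.9 | 0 |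
| spring | 60.0 | 6.4 | 6.3 | 0.4 |
| spring | 80.0 | 6.9 | 6.1 | 0.1 |
| dawn | 6.00 | 2.9 | 3.0 | 69.4 |
| dawn | 8.00 | 3.6 | 4.0 | 59.8 |
| dawn | 12.0 | 6.1 | 4.9 | 39.9 |
| dawn | 20.0 | 9.0 | 5.7 | 0.3 |
| dawn | 30.0 | 9.7 | 6.2 | 0.1 |
| dawn | 50.0 | 9.8 | 6.1 | 0 |
| dawn | 80.0 | 9.7 | 6.1 | 0 |

(readings scatter by 0.3 percentage points)

- as a solid, counted per litre of solution: solid substrate
- at the start none of the solid substrate is in solution

- share of other capture product in other capture product plus target at 1.0 min
- share of other capture product in other capture product plus target at 1.5 h

In the runs so far, the end yield of other capture product rises with the second nucleophile. The dawn run gives 0.0882 M⁻¹ as the end fraction of other capture product over the charge of second nucleophile, the capture per molar. The last spring reading gives 0.0920 M⁻¹, close to it given the scatter. On this flask's charge, the capture per molar gives 13.2 % of the solid substrate charged. Target ended at 6.1 % in both runs.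

Two chemists part over the early reading. The first made the forecast: 54 % at 1.0 min and 68.4 % at 1.5 h. Its ground is “Conversion, not time, is the useful axis”. The second chemist holds that, early on, a molar of either nucleophile catches alike. The share then follows the charges, which gives 43.5 % at 1.0 min.

The flask gives 37.1 % at 1.0 min and 68.6 % at 1.5 h. The forecast stands 17 percentage points too high early, and the second chemist's figure lies nearer. The forecast's view keeps the end of the run, where the two yields are flat and its share holds.

    starting material → intermediate (k = 0.0460 s⁻¹)
    first nucleophile + intermediate → target (k = 4.50 M⁻¹ s⁻¹)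
    second nucleophile + intermediate → other capture product (k = 2.60 M⁻¹ s⁻¹)
    intermediate → solvolysis product (k = 23.0 s⁻¹)
    2 first nucleophile → self-condensation product (k = 0.00250 M⁻¹ s⁻¹)
    solid substrate ⇌ starting material, rate k6*(cs6 - [starting material]) while solid is left; crystals form when [starting material] > cs6 (solubility = 0.0790 M, k = 0.0240 s⁻¹)

In this flask at 0.171 h the intermediate goes to solvolysis product 6.3 times as fast as to other capture product, and at the end 87 % of the second nucleophile is still there, near the pseudo-first-order case of a partner in excess. At that end, other capture product in this flask, at 12.9 % against the 13.2 % from the capture per molar, is a small correction beside solvolysis product at 81.2 %.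

The neighbour with 0.38 M of solid substrate is charged with 1.50 M of second nucleophile, so the capture per molar again gives 13.2 %. Computed, that neighbour holds 12.6 % of other capture product beside 12.0 % of target, a share of 51.1 %.

The data were computed for substances that don't exist.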